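The vessel is closed, stirred and held at one temperature, and in it substrate and coupling partner give product.

| setting | alpha | epsilon | zeta | delta | gamma |
|---|---|---|---|---|---|
| substrate | 0.250 M | 0.250 M | 0.250 M | 0.500 M | 0.0500 M |
| coupling partner | 0.375 M | 0.375 M | 1.10 M | 0.375 M | 0.0750 M |
| product |  | 0.120 M |  |  |  |
| time |  |  |  |  | 37 min |

| run | time / min | [product] / M |
|---|---|---|
| alpha run | 5.3 | 0.0227 |
| alpha run | 11 | 0.0625 |
| alpha run | 16 | 0.0947 |
| alpha run | 21 | 0.1238 |
| alpha run | 26 | 0.1463 |
| alpha run | 32 | 0.1656 |
| alpha run | 37 | 0.1775 |
| epsilon run | 5.3 | 0.1415 |
| epsilon run | 11 | 0.1831 |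
| epsilon run | 16 | 0.2178 |
| epsilon run | 21 | 0.2420 |
| epsilon run | 26 | 0.2651 |
| epsilon run | 32 | 0.2825 |
| epsilon run | 37 | 0.2972 |
| zeta run | 5.3 | 0.0251 |
| zeta run | 11 | 0.0660 |
| zeta run | 16 | 0.0974 |
| zeta run | 21 | 0.1268 |
| zeta run | 26 | 0.1490 |
| zeta run | 32 | 0.1738 |
| zeta run | 37 | 0.1879 |
| delta run | 5.3 | 0.0327 |
| delta run | 11 | 0.0934 |
| delta run | 16 | 0.1373 |
| delta run | 21 | 0.1707 |
| delta run | 26 | 0.2001 |
| delta run | 32 | 0.2230 |
| delta run | 37 | 0.2401 |

(standard deviation of a reading: 0.001 M)

- Overall: substrate + coupling partner -> product.
- Constant volume, constant temperature.
- Bound and free are read together.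
- "The second partner" is coupling partner.
- An order is taken over about fifteen percent of the charge, up and down.

- reaction order in [coupling partner] at the outset, round the charge of the alpha run, defined at two percent of the substrate turned into product
- reaction order in [substrate] at the outset, round the charge of the alpha run, defined at two percent of the substrate turned into product (one fixed amount of product, the same in the runs compared)
- product in the gamma run at 37 min, as a share of the substrate charged

I carry one quantity. Between 11 min and 21 min of the alpha run it reads 0.139 M⁻¹ min⁻¹. This is the mixed constant, an apparent second-order constant: the rate of product formation divided by [substrate] and [coupling partner] as the product made leaves them. Over the same span the delta run, which differs from alpha in its larger substrate charge, reads 0.0865 M⁻¹ min⁻¹, lower than alpha, so this constant is not constant between these two runs. The gamma run holds both charges at alpha's divided by 5.00, with substrate the limiting reagent.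

Alpha's first two readings, drawn back, reach zero at 2.05 min, so I allow gamma 35.0 min of reaction. Alpha's constant unchanged, integrated over that time, gives 27.9 %, which I take as my floor for gamma. A constant rising in full proportion to the dilution makes the reaction first order overall, so gamma repeats alpha's share at 37 min, which is 71.0 %, and I take that as my ceiling. Taking the geometric middle, the constant multiplied by the square root of 5.00, I commit to 48.3 %.

The forecast gives 0.1 for the order in [coupling partner], 0.4 for the order in [substrate] and 17 % for the gamma share, calling gamma “roughly first order in each”, and that share stands below my floor.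

The flask gives 0.28 for the order in [coupling partner], 0.47 for the order in [substrate] and 43.9 % for the gamma share. The share lies inside my bracket , a little below my middle.

    substrate ⇌ intermediate + by-product (0.2694 min⁻¹, 0.2772 M⁻¹ min⁻¹)
    intermediate + coupling partner → product (0.3588 M⁻¹ min⁻¹)
    substrate + coupling partner ⇌ idle substrate-reagent adduct, settled at all times (6.480 M⁻¹)
    coupling partner + by-product ⇌ reagent-by-product salt, settled at all times (3.810 M⁻¹)

Read backwards from that share over the time I allowed, gamma's mixed constant, as an average, is 0.265 M⁻¹ min⁻¹, twice the reading from alpha. In the zeta run, with the larger charge of coupling partner, the same quotient reads 0.0394 M⁻¹ min⁻¹, lower than the reading from alpha. The association of substrate and coupling partner to the idle substrate-reagent adduct flattens the order in [coupling partner] round the alpha charge: the same flask without that association gives 0.62 in place of 0.28.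

Readings and results were generated by integration with constants of no real substance, and the scatter is random.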